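**Convention.** Lignan locants are used. C7, C8, C9 and Ar2 (3,4-dimethoxyphenyl) belong to one C6C3 half; C7', C8', C9' and Ar1 (4-hydroxy-3-methoxyphenyl) belong to the other. Ring A is O–C7'–C8'–C8–C9 and ring B is O–C7–C8–C8'–C9'. The target 17 is (7S,8R,7'R,8'S).

## The problem

Target 17 is a 7,9':7',9-diepoxylignan. Ring A and ring B are two tetrahydrofurans cis-fused across C8–C8', with Ar2 on C7, Ar1 on C7' and an acetoxy group on the bridgehead C8'. Four contiguous stereocentres must be set, one of them (C8') fully substituted and oxygenated. Both aryl groups are exo, that is, cis to the bridgehead substituent on the neighbouring carbon. The two halves differ in methylation and in bridgehead oxidation, so the skeleton cannot come from dimerising one C6C3 unit. The stereocentres depend on each other: cis fusion is enforced by the bicycle, a substituent at C7' can steer C8' and C8 when ring A closes, and Ar2 should take the convex face when ring B closes last. One centre of reagent-controlled origin (C7') is therefore enough. The fragile points are the two benzylic ether carbons (C7 is a veratryl ether that ionises with acid; C7' lies para to a phenol and is a quinone methide precursor) and the tertiary acetate, which is slow to form and migrates to any free neighbouring hydroxyl. The phenol must also be told apart from the tertiary alcohol at the acylation stage. The key step rests on one feature: the carbinol carbon C8' is linked through C7' and the ring A oxygen to C9, so a ketyl at C8' and a C8=C7 styrene sit 1,5 to each other in an α-cinnamyloxy ketone.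

## Retrosynthesis

**17 ⇒ 15 (through 16).** The O–acetyl bond at C8' is cut last. Acetylating only the tertiary hydroxyl of 15 beside a free phenol is not possible, so both are acetylated to 16 and the aryl acetate is then removed by aminolysis, which a tertiary alkyl acetate withstands. Carrying the aryl pivalate past the acetylation would save one operation, but it would rest on selectivity between a hindered aryl ester and an acetate activated by two β-oxygens, so the pivalate is removed first (15 ⇐ 14). The forward step must acylate a hindered bridgehead alcohol without acid, because the C7 veratryl ether would epimerise.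

**14 ⇒ 13.** The C7–O bond of ring B is cut. This cut is preferred to C9'–O because it leaves an unfunctionalised benzylic CH2 in 13: the electron-rich Ar2 ring is itself the handle for hydride abstraction, and the acid-labile veratryl ether is formed late. Precursor 13 is monocyclic with three stereocentres. The forward reaction must oxidise C7 only, which is why Ar1 stays acylated, and must place Ar2 on the convex face.

**13 ⇒ 12 ⇒ 11 (key disconnection).** After adding back the silyl group (12), the C8–C8' bond is cut. This removes ring A and two stereocentres (C8' quaternary, C8) at once and leaves acyclic ketone 11 with one stereocentre. A cut at C7'–C8' or at C7'–O would keep the quaternary carbinol in the precursor. The forward reaction must turn the C8' carbonyl into a ketyl, close ring A 5-exo onto C8 faster than the α C–O bonds are cleaved reductively, and relay the C7' configuration to C8 and C8'.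

**11 ⇒ 10 ⇒ 9.** These are functional-group changes only: the C8' ketone comes from the secondary alcohol of 10, and the silyl ether from the primary hydroxyl of diol 9. The ketone is made immediately before use because C7' is then benzylic and α to a carbonyl.

**9 ⇒ 8 + 7.** The C7'–O ether bond is cut. Opening epoxy alcohol 8 at its benzylic carbon with allylic alcohol 7 forms the ether, the C7' configuration (by inversion) and the 8',9'-diol in one step. A Williamson alkylation at a C7' alkoxide would need a differentiated triol and strong base, which the aryl ester would not survive. The forward reaction must be C3-selective and stereospecific.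

**8 ⇒ 4 ⇒ 2 ⇒ 1; 7 ⇒ 5.** Epoxide 8 comes from allylic alcohol 4 by catalytic asymmetric epoxidation, the only step that introduces absolute configuration. Alcohol 4 comes from ferulic acid 1 by phenol pivaloylation (2) and carboxyl reduction. Alcohol 7 comes from 3,4-dimethoxycinnamic acid 5 by the same reduction. The pivalate is on before the epoxidation because a 4-acyloxy ring makes the aryl epoxide far less prone to ionise than a 4-alkoxy ring.

## Roads not taken

**Alternative 1:** Arylketene (2+2) cycloaddition, then ring expansion.
- Cut: C8–C9 and C7'–C8', with the ring A oxygen inserted afterwards. Silyl enol ether A2, a ring B dihydrofuran carrying Ar2 at C7, would react with [4-(benzyloxy)-3-methoxyphenyl]ketene A3 to give cyclobutanone A1. Baeyer–Villiger oxidation with migration of the benzylic C7' and reduction of the lactone carbonyl to C9H2 would complete ring A.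
- Merits: two C–C bonds and both bridgehead centres form in one convergent step, the C8' oxygen is present from the start, and no reducing metal is needed.
- Weak points: monoaryl ketenes dimerise readily and are sluggish toward enol ethers. Ketene cycloadditions usually place the larger ketene substituent endo, so exo Ar1 would need epimerisation of a 3-siloxycyclobutanone, a ring that opens by retro-aldol cleavage with base or on loss of silicon. The lactone must then be reduced to the ether beside two benzylic C–O bonds, and the benzyl group removed by hydrogenolysis in their presence. A2 must also be made enantioenriched, and its C7 centre is β to a latent ketone.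
- Comparison: this road is more convergent in C–C bond formation. The chosen plan sets against it one catalytic asymmetric step, a defined chair transition state for C8 and C8', and no lactone-to-ether reduction.

**Alternative 2:** Double benzylic cyclisation of an acyclic pentaol.
- Cut: C7–O and C7'–O. Acid would ionise both benzylic alcohols of pentaol A5, and the C9' and C9 hydroxyls would capture the cations to close rings B and A, giving A4. A4 is identical in structure with 15.
- Merits: a very short endgame, no oxidant, and no need to control either benzylic centre before the cyclisation, since both are set by the bicycle. In these respects it is better than steps 8–11 of the chosen route.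
- Weak points: the C7' cation lies next to the free tertiary C8' hydroxyl, which invites a semipinacol shift. The C7' hydroxyl can capture the C7 cation to give a 2,5-diaryltetrahydrofuran. The real difficulty, the C8/C8' pair with its quaternary carbinol, must be built in an open chain by separate asymmetric chemistry.
- Comparison: the chosen plan sets against the shorter endgame a quaternary centre formed in a ring-closing step under control of C7'. The two routes share the last acetylation problem.

**Alternative 3:** Norrish–Yang closure of ring A.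
- Cut: C7'–C8'. Irradiation of ring B ketone A7 would transfer a hydrogen from the C7' methylene of its arylmethyl ether to the excited C8' carbonyl oxygen. The resulting 1,5-biradical would couple to give A6 with the tertiary hydroxyl in place.
- Merits: no reagent, redox-neutral, the tether doubles as the C7' source, and no α-alkoxy ketone is exposed to a reductant. In step economy of the key event it is better than the chosen route.
- Weak points: the two aryl chromophores absorb more strongly than the aliphatic carbonyl. An α-alkoxy cyclic ketone is prone to α-cleavage. A7 is a β-alkoxy ketone epimerisable at C8 and liable to eliminate the C9 ether. The C7' configuration is left to the conformational dynamics of a flexible biradical. The benzyl group must finally be hydrogenolysed beside two benzylic ethers.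
- Comparison: the chosen plan sets against the reagent-free step a closure whose three stereochemical relationships follow from a known transition-state model.

Key step: step 8

## Route

Step 1
Reactants: 1 ferulic acid, (E)-3-(4-hydroxy-3-methoxyphenyl)prop-2-enoic acid
Product: 2 (E)-3-[3-methoxy-4-(pivaloyloxy)phenyl]prop-2-enoic acid
Conditions: PivCl (1.2 equiv), 2 M aq NaOH, THF, 0 °C; then 1 M HCl
Reagents that add atoms: pivaloyl chloride, CC(C)(C)C(Cl)=O
Why: Schotten–Baumann acylation; the phenoxide outcompetes the conjugated carboxylate for the acid chloride and any mixed anhydride is hydrolysed on work-up. The hindered aryl ester keeps Ar1 electron-poor for the epoxide and DDQ steps.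

Step 2
Reactants: 2 (E)-3-[3-methoxy-4-(pivaloyloxy)phenyl]prop-2-enoic acid
Product: 4 (E)-4-(3-hydroxyprop-1-en-1-yl)-2-methoxyphenyl pivalate, via isobutyl carbonic mixed anhydride 3 (not isolated)
Conditions: i-BuOCOCl, N-methylmorpholine, THF, −15 °C; then NaBH4, H2O, 0 °C
Reagents that add atoms: isobutyl chloroformate, CC(C)COC(Cl)=O (its atoms are carried in 3 only; 4 gains hydrogen alone)
Why: Mixed-anhydride activation and borohydride reduction of a cinnamic acid to the cinnamyl alcohol; hydride attacks the acyl carbonyl 1,2, and the hindered aryl pivalate is left alone at 0 °C.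

Step 3
Reactants: 5 3,4-dimethoxycinnamic acid, (E)-3-(3,4-dimethoxyphenyl)prop-2-enoic acid
Product: 7 (E)-3-(3,4-dimethoxyphenyl)prop-2-en-1-ol, via isobutyl carbonic mixed anhydride 6 (not isolated)
Conditions: i-BuOCOCl, N-methylmorpholine, THF, −15 °C; then NaBH4, H2O, 0 °C
Reagents that add atoms: isobutyl chloroformate, CC(C)COC(Cl)=O (its atoms are carried in 6 only; 7 gains hydrogen alone)
Why: Same mixed-anhydride/borohydride reduction as in step 2; the alkene geometry is untouched.

Step 4
Reactants: 4 (E)-4-(3-hydroxyprop-1-en-1-yl)-2-methoxyphenyl pivalate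
Product: 8 4-[(2S,3S)-3-(hydroxymethyl)oxiran-2-yl]-2-methoxyphenyl pivalate (trans epoxide)
Conditions: Ti(OiPr)4 (10 mol %), L-(+)-diisopropyl tartrate (12 mol %), t-BuOOH (2 equiv, decane), 4 Å MS, CH2Cl2, −20 °C
Reagents that add atoms: tert-butyl hydroperoxide, CC(C)(C)OO
Why: Sharpless asymmetric epoxidation of an (E)-cinnamyl alcohol; the L-(+)-tartrate catalyst delivers oxygen to the face that gives the (2S,3S) epoxide. The 4-acyloxy ring keeps the benzylic epoxide carbon from ionising under the catalytic, sieve-dried conditions.

Step 5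
Reactants: 8 4-[(2S,3S)-3-(hydroxymethyl)oxiran-2-yl]-2-methoxyphenyl pivalate; 7 (E)-3-(3,4-dimethoxyphenyl)prop-2-en-1-ol
Product: 9 4-[(1R,2S)-1-{[(E)-3-(3,4-dimethoxyphenyl)prop-2-en-1-yl]oxy}-2,3-dihydroxypropyl]-2-methoxyphenyl pivalate
Conditions: 7 (4.2 equiv), Ti(OiPr)4 (1.0 equiv), toluene, i-PrOH stripped in vacuo; then 8, toluene, 40 °C; 10% aq tartaric acid
Reagents that add atoms: none
Why: Titanium-mediated C3-selective opening of a 2,3-epoxy alcohol by an alcohol; the epoxy alkoxide binds titanium and the benzylic carbon is attacked anti by a titanium-bound cinnamyl alkoxide, so inversion gives (R)-C7' and the C8' carbinol keeps its configuration. Exchanging the isopropoxide ligands beforehand removes the competing nucleophile, and excess 7 is recovered.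

Step 6
Reactants: 9 4-[(1R,2S)-1-{[(E)-3-(3,4-dimethoxyphenyl)prop-2-en-1-yl]oxy}-2,3-dihydroxypropyl]-2-methoxyphenyl pivalate
Product: 10 4-[(1R,2S)-3-[(tert-butyldimethylsilyl)oxy]-1-{[(E)-3-(3,4-dimethoxyphenyl)prop-2-en-1-yl]oxy}-2-hydroxypropyl]-2-methoxyphenyl pivalate
Conditions: TBSCl (1.05 equiv), imidazole, CH2Cl2, 0 °C
Reagents that add atoms: tert-butyldimethylsilyl chloride, CC(C)(C)[Si](C)(C)Cl
Why: Selective silylation of the primary hydroxyl of a 1,2-diol on steric grounds.

Step 7
Reactants: 10 4-[(1R,2S)-3-[(tert-butyldimethylsilyl)oxy]-1-{[(E)-3-(3,4-dimethoxyphenyl)prop-2-en-1-yl]oxy}-2-hydroxypropyl]-2-methoxyphenyl pivalate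
Product: 11 4-[(1R)-3-[(tert-butyldimethylsilyl)oxy]-1-{[(E)-3-(3,4-dimethoxyphenyl)prop-2-en-1-yl]oxy}-2-oxopropyl]-2-methoxyphenyl pivalate
Conditions: Dess–Martin periodinane, NaHCO3, CH2Cl2, 0 °C; used at once
Reagents that add atoms: none
Why: Dess–Martin oxidation of a secondary alcohol under buffered, near-neutral conditions, chosen so that the now benzylic and α-keto C7' centre is not enolised; the ketone is not stored.

Step 8
Reactants: 11 4-[(1R)-3-[(tert-butyldimethylsilyl)oxy]-1-{[(E)-3-(3,4-dimethoxyphenyl)prop-2-en-1-yl]oxy}-2-oxopropyl]-2-methoxyphenyl pivalate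
Product: 12 4-[(2R,3S,4S)-3-{[(tert-butyldimethylsilyl)oxy]methyl}-4-(3,4-dimethoxybenzyl)-3-hydroxyoxolan-2-yl]-2-methoxyphenyl pivalate (Ar1 cis to OH; CH2OTBS cis to the veratrylmethyl group)
Conditions: SmI2 (2.5 equiv), HMPA (10 equiv), t-BuOH (2 equiv), THF, −78 °C, 11 added slowly; aq NH4Cl
Reagents that add atoms: none
Why: SmI2–HMPA transfers one electron to the C8' carbonyl; the samarium ketyl adds to C8 of the (E)-styrene unit, and the benzylic C7 radical is reduced by a second equivalent of divalent samarium and protonated by t-BuOH to the veratrylmethyl group. The closest known reaction type is the SmI2-mediated ketyl–olefin cyclisation of unsaturated ketones with styrene or acrylate acceptors, which has also been run on α-oxygenated carbonyl compounds. Ring A closes in the 5-exo-trig mode (C8'–C7'–O–C9–C8) and the C8–C8' bond is formed. C8 is controlled by C7': in the chair-like transition state Ar1 is pseudo-equatorial, so the alkene reacts on the face away from Ar1 and the 7',8-trans ring results. C8' is controlled by the ketyl: the HMPA-solvated oxygen–samarium group turns away from the alkene, so the hydroxyl ends trans to the C8 arm and cis to Ar1, and the CH2OTBS group ends cis to the C8 arm as ring B requires. The step needs cyclisation to win over two-electron cleavage of the C7'–O or C9'–O bond α to the carbonyl and over enolisation at C7'. The conjugated acceptor makes the unimolecular 5-exo step much faster than a second, bimolecular electron transfer to the ketyl, and at −78 °C the ketone is consumed as it enters the flask. The aryl pivalate and the silyl ether are not reduced under these conditions.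

Step 9
Reactants: 12 4-[(2R,3S,4S)-3-{[(tert-butyldimethylsilyl)oxy]methyl}-4-(3,4-dimethoxybenzyl)-3-hydroxyoxolan-2-yl]-2-methoxyphenyl pivalate
Product: 13 4-[(2R,3S,4S)-4-(3,4-dimethoxybenzyl)-3-hydroxy-3-(hydroxymethyl)oxolan-2-yl]-2-methoxyphenyl pivalate
Conditions: Bu4NF, AcOH (1:1), THF, 0 °C to rt
Reagents that add atoms: none
Why: Fluoride cleavage of a primary silyl ether; buffering with acetic acid keeps the medium from attacking the aryl pivalate.

Step 10
Reactants: 13 4-[(2R,3S,4S)-4-(3,4-dimethoxybenzyl)-3-hydroxy-3-(hydroxymethyl)oxolan-2-yl]-2-methoxyphenyl pivalate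
Product: 14 4-[(1R,3aR,4S,6aS)-4-(3,4-dimethoxyphenyl)-6a-hydroxytetrahydro-1H,3H-furo[3,4-c]furan-1-yl]-2-methoxyphenyl pivalate (7S,8R,7'R,8'S; both aryl groups exo)
Conditions: DDQ (1.1 equiv), 2,6-dichloropyridine, 4 Å MS, CH2Cl2, 0 °C
Reagents that add atoms: none
Why: DDQ-mediated benzylic C–H oxidation of an electron-rich alkylarene with intramolecular capture by a hydroxyl; hydride abstraction occurs at C7 of the dimethoxyphenyl ring only (Ar1 is deactivated by the pivalate), and the C9' hydroxyl closes ring B, necessarily cis-fused. Ar2 should take the convex face in the kinetic capture of the planar cation, giving (S)-C7; the remaining C7 hydrogen then lies on the concave face, which should slow a second oxidation, and the pyridine base prevents acid-mediated epimerisation.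

Step 11
Reactants: 14 4-[(1R,3aR,4S,6aS)-4-(3,4-dimethoxyphenyl)-6a-hydroxytetrahydro-1H,3H-furo[3,4-c]furan-1-yl]-2-methoxyphenyl pivalate
Product: 15 4-[(1R,3aR,4S,6aS)-4-(3,4-dimethoxyphenyl)-6a-hydroxytetrahydro-1H,3H-furo[3,4-c]furan-1-yl]-2-methoxyphenol
Conditions: K2CO3 (0.2 equiv), MeOH, rt
Reagents that add atoms: none
Why: Base-catalysed methanolysis of an aryl ester (phenoxide leaving group); the ethers and the tertiary alcohol are inert, and the mild base at room temperature should not open the C7' ether through a quinone methide.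

Step 12
Reactants: 15 4-[(1R,3aR,4S,6aS)-4-(3,4-dimethoxyphenyl)-6a-hydroxytetrahydro-1H,3H-furo[3,4-c]furan-1-yl]-2-methoxyphenol
Product: 17 (3R,3aS,6S,6aR)-6-(3,4-dimethoxyphenyl)-3-(4-hydroxy-3-methoxyphenyl)tetrahydro-1H,3H-furo[3,4-c]furan-3a-yl acetate, via diacetate 16 (not isolated)
Conditions: Ac2O (6 equiv), DMAP (1 equiv), Et3N, CH2Cl2, rt to 35 °C; then pyrrolidine (excess), 0 °C
Reagents that add atoms: acetic anhydride, CC(=O)OC(C)=O
Why: DMAP-catalysed acylation acetylates both the phenol and the hindered tertiary alcohol without acid; pyrrolidine then destroys excess anhydride and aminolyses only the aryl acetate, an activated ester, while the tertiary alkyl acetate is untouched. No stereocentre is affected.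

## Compound list

1 | ferulic acid, (E)-3-(4-hydroxy-3-methoxyphenyl)prop-2-enoic acid | COc1cc(/C=C/C(=O)O)ccc1O | starting material
2 | (E)-3-[3-methoxy-4-(pivaloyloxy)phenyl]prop-2-enoic acid | COc1cc(/C=C/C(=O)O)ccc1OC(=O)C(C)(C)C | intermediate
3 | (E)-3-[3-methoxy-4-(pivaloyloxy)phenyl]prop-2-enoic isobutyl carbonic anhydride | COc1cc(/C=C/C(=O)OC(=O)OCC(C)C)ccc1OC(=O)C(C)(C)C | intermediate
4 | (E)-4-(3-hydroxyprop-1-en-1-yl)-2-methoxyphenyl pivalate | COc1cc(/C=C/CO)ccc1OC(=O)C(C)(C)C | intermediate
5 | 3,4-dimethoxycinnamic acid, (E)-3-(3,4-dimethoxyphenyl)prop-2-enoic acid | COc1ccc(/C=C/C(=O)O)cc1OC | starting material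
6 | (E)-3-(3,4-dimethoxyphenyl)prop-2-enoic isobutyl carbonic anhydride | COc1ccc(/C=C/C(=O)OC(=O)OCC(C)C)cc1OC | intermediate
7 | (E)-3-(3,4-dimethoxyphenyl)prop-2-en-1-ol | COc1ccc(/C=C/CO)cc1OC | intermediate
8 | 4-[(2S,3S)-3-(hydroxymethyl)oxiran-2-yl]-2-methoxyphenyl pivalate | OC[C@@H]1O[C@H]1c1ccc(OC(=O)C(C)(C)C)c(OC)c1 | intermediate
9 | 4-[(1R,2S)-1-{[(E)-3-(3,4-dimethoxyphenyl)prop-2-en-1-yl]oxy}-2,3-dihydroxypropyl]-2-methoxyphenyl pivalate | COc1cc([C@@H](OC/C=C/c2ccc(OC)c(OC)c2)[C@@H](O)CO)ccc1OC(=O)C(C)(C)C | intermediate
10 | 4-[(1R,2S)-3-[(tert-butyldimethylsilyl)oxy]-1-{[(E)-3-(3,4-dimethoxyphenyl)prop-2-en-1-yl]oxy}-2-hydroxypropyl]-2-methoxyphenyl pivalate | COc1cc([C@@H](OC/C=C/c2ccc(OC)c(OC)c2)[C@@H](O)CO[Si](C)(C)C(C)(C)C)ccc1OC(=O)C(C)(C)C | intermediate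
11 | 4-[(1R)-3-[(tert-butyldimethylsilyl)oxy]-1-{[(E)-3-(3,4-dimethoxyphenyl)prop-2-en-1-yl]oxy}-2-oxopropyl]-2-methoxyphenyl pivalate | COc1cc([C@@H](OC/C=C/c2ccc(OC)c(OC)c2)C(=O)CO[Si](C)(C)C(C)(C)C)ccc1OC(=O)C(C)(C)C | intermediate
12 | 4-[(2R,3S,4S)-3-{[(tert-butyldimethylsilyl)oxy]methyl}-4-(3,4-dimethoxybenzyl)-3-hydroxyoxolan-2-yl]-2-methoxyphenyl pivalate | COc1cc([C@H]2OC[C@H](Cc3ccc(OC)c(OC)c3)[C@]2(O)CO[Si](C)(C)C(C)(C)C)ccc1OC(=O)C(C)(C)C | intermediate
13 | 4-[(2R,3S,4S)-4-(3,4-dimethoxybenzyl)-3-hydroxy-3-(hydroxymethyl)oxolan-2-yl]-2-methoxyphenyl pivalate | COc1cc([C@H]2OC[C@H](Cc3ccc(OC)c(OC)c3)[C@]2(O)CO)ccc1OC(=O)C(C)(C)C | intermediate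
14 | 4-[(1R,3aR,4S,6aS)-4-(3,4-dimethoxyphenyl)-6a-hydroxytetrahydro-1H,3H-furo[3,4-c]furan-1-yl]-2-methoxyphenyl pivalate | COc1cc([C@H]2OC[C@@H]3[C@@H](c4ccc(OC)c(OC)c4)OC[C@]23O)ccc1OC(=O)C(C)(C)C | intermediate
15 | 4-[(1R,3aR,4S,6aS)-4-(3,4-dimethoxyphenyl)-6a-hydroxytetrahydro-1H,3H-furo[3,4-c]furan-1-yl]-2-methoxyphenol | COc1cc([C@H]2OC[C@@H]3[C@@H](c4ccc(OC)c(OC)c4)OC[C@]23O)ccc1O | intermediate
16 | 4-[(1R,3aR,4S,6aS)-6a-acetoxy-4-(3,4-dimethoxyphenyl)tetrahydro-1H,3H-furo[3,4-c]furan-1-yl]-2-methoxyphenyl acetate | COc1cc([C@H]2OC[C@@H]3[C@@H](c4ccc(OC)c(OC)c4)OC[C@]23OC(C)=O)ccc1OC(C)=O | intermediate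
17 | (3R,3aS,6S,6aR)-6-(3,4-dimethoxyphenyl)-3-(4-hydroxy-3-methoxyphenyl)tetrahydro-1H,3H-furo[3,4-c]furan-3a-yl acetate | COc1cc([C@H]2OC[C@@H]3[C@@H](c4ccc(OC)c(OC)c4)OC[C@]23OC(C)=O)ccc1O | target

## Step count and points of risk

Total: 12 steps. Longest linear sequence: 11 steps (1 to 17 through steps 1, 2 and 4–12); step 3 is a one-step branch.

**Step 8 (key step).** The most likely failure is reductive cleavage of the C7'–O or C9'–O bond: a second electron reaches the ketyl before it cyclises and the resulting carbanion expels the α-alkoxide. Loss of configuration at C7' by enolisation in the alkoxide-containing medium, or incomplete facial control at C8', are lesser risks. Fallback: from 11, the ketyl is generated as an O-stannyl ketyl in a radical chain (Bu3SnH, AIBN, benzene, 80 °C), which offers no second electron. The same 5-exo closure should give the tributylstannyl ether of 12, F1, which a KF work-up hydrolyses to 12. Lower diastereoselectivity at the higher temperature would have to be accepted.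

**Step 5.** Three processes may interfere: transfer of residual isopropoxide in place of the cinnamyl alkoxide, titanium-catalysed transesterification of the aryl pivalate, and Lewis-acid ionisation of the electron-rich allylic alcohol 7. Fallback: from 8, the epoxide is opened with allyl alcohol as co-solvent (Ti(OiPr)4, 40 °C) to 4-[(1R,2S)-1-(allyloxy)-2,3-dihydroxypropyl]-2-methoxyphenyl pivalate F2. Cross-metathesis of F2 with commercial 3,4-dimethoxystyrene, using the second-generation Hoveyda–Grubbs catalyst RuCl2(H2IMes)(=CH-C6H4-2-OiPr) in CH2Cl2 at 40 °C, installs the (E)-aryl alkene and returns to 9.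

**Step 10.** Hydride abstraction from a benzylic CH2 that carries no oxygen may be slow, so that oxidation of the product's benzylic ether C–H competes. Capture of the C7 cation may also show poor facial selectivity. Fallback: from 13, oxidation is driven to the ketone on purpose (DDQ, 2.5 equiv, CH2Cl2/H2O) to give the 4-(3,4-dimethoxybenzoyl) analogue of 13, F3, expected largely as its cyclic hemiketal. Luche reduction (NaBH4, CeCl3·7H2O, MeOH, −40 °C) gives the benzylic alcohol F4 as an epimer mixture. Catalytic camphorsulfonic acid in CH2Cl2 at 0 °C then closes ring B through the benzylic cation, the classical furofuran closure, and rejoins the route at 14.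

**Step 12.** Acylation of the bridgehead tertiary hydroxyl, flanked by the cis Ar1 group, may stall, leaving the phenol acetate as the only site acylated. Fallback: from 14, where the phenol is still masked, the potassium alkoxide is formed (KN(SiMe3)2, THF, −78 °C) and trapped with acetyl chloride to give the 8'-acetate 4'-pivalate F5. The aryl pivalate is then cleaved by aminolysis (MeNH2, THF/MeOH, rt), which the tertiary acetate should survive, arriving directly at 17.

## Further compounds

F1 | step 8 | 4-[(2R,3S,4S)-3-{[(tert-butyldimethylsilyl)oxy]methyl}-4-(3,4-dimethoxybenzyl)-3-[(tributylstannyl)oxy]oxolan-2-yl]-2-methoxyphenyl pivalate | COc1cc([C@H]2OC[C@H](Cc3ccc(OC)c(OC)c3)[C@]2(O[Sn](CCCC)(CCCC)CCCC)CO[Si](C)(C)C(C)(C)C)ccc1OC(=O)C(C)(C)C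
F2 | step 5 | 4-[(1R,2S)-1-(allyloxy)-2,3-dihydroxypropyl]-2-methoxyphenyl pivalate | COc1cc([C@@H](OCC=C)[C@@H](O)CO)ccc1OC(=O)C(C)(C)C
F3 | step 10 | 4-[4-(3,4-dimethoxybenzoyl)-3-hydroxy-3-(hydroxymethyl)oxolan-2-yl]-2-methoxyphenyl pivalate, ring configuration as in 13 | COc1cc([C@H]2OC[C@H](C(=O)c3ccc(OC)c(OC)c3)[C@]2(O)CO)ccc1OC(=O)C(C)(C)C
F4 | step 10 | 4-[4-[(3,4-dimethoxyphenyl)(hydroxy)methyl]-3-hydroxy-3-(hydroxymethyl)oxolan-2-yl]-2-methoxyphenyl pivalate, ring configuration as in 13, carbinol epimers | COc1cc([C@H]2OC[C@H](C(O)c3ccc(OC)c(OC)c3)[C@]2(O)CO)ccc1OC(=O)C(C)(C)C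
F5 | step 12 | 4-[(1R,3aR,4S,6aS)-6a-acetoxy-4-(3,4-dimethoxyphenyl)tetrahydro-1H,3H-furo[3,4-c]furan-1-yl]-2-methoxyphenyl pivalate | COc1cc([C@H]2OC[C@@H]3[C@@H](c4ccc(OC)c(OC)c4)OC[C@]23OC(C)=O)ccc1OC(=O)C(C)(C)C
A1 | alternative 1 | 7-[4-(benzyloxy)-3-methoxyphenyl]-1-[(tert-butyldimethylsilyl)oxy]-4-(3,4-dimethoxyphenyl)-3-oxabicyclo[3.2.0]heptan-6-one, cis-fused, C7 aryl exo | COc1cc([C@H]2C(=O)[C@@H]3[C@@H](c4ccc(OC)c(OC)c4)OC[C@]23O[Si](C)(C)C(C)(C)C)ccc1OCc1ccccc1
A2 | alternative 1 | tert-butyl{[(5S)-5-(3,4-dimethoxyphenyl)-2,5-dihydrofuran-3-yl]oxy}dimethylsilane | COc1ccc([C@H]2OCC(O[Si](C)(C)C(C)(C)C)=C2)cc1OC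
A3 | alternative 1 | [4-(benzyloxy)-3-methoxyphenyl]ketene | COc1cc(C=C=O)ccc1OCc1ccccc1
A4 | alternative 2 | 4-[(1R,3aR,4S,6aS)-4-(3,4-dimethoxyphenyl)-6a-hydroxytetrahydro-1H,3H-furo[3,4-c]furan-1-yl]-2-methoxyphenol | COc1cc([C@H]2OC[C@@H]3[C@@H](c4ccc(OC)c(OC)c4)OC[C@]23O)ccc1O
A5 | alternative 2 | 1-(3,4-dimethoxyphenyl)-4-(4-hydroxy-3-methoxyphenyl)-2,3-bis(hydroxymethyl)butane-1,3,4-triol, C8 and C8' as in the target, benzylic carbinols as epimer mixtures | COc1ccc(C(O)[C@@H](CO)[C@](O)(CO)C(O)c2ccc(O)c(OC)c2)cc1OC
A6 | alternative 3 | (1R,3aR,4S,6aS)-1-[4-(benzyloxy)-3-methoxyphenyl]-4-(3,4-dimethoxyphenyl)tetrahydro-1H,3H-furo[3,4-c]furan-6a-ol | COc1cc([C@H]2OC[C@@H]3[C@@H](c4ccc(OC)c(OC)c4)OC[C@]23O)ccc1OCc1ccccc1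
A7 | alternative 3 | (4R,5S)-4-({[4-(benzyloxy)-3-methoxyphenyl]methoxy}methyl)-5-(3,4-dimethoxyphenyl)oxolan-3-one | COc1ccc([C@H]2OCC(=O)[C@@H]2COCc2ccc(OCc3ccccc3)c(OC)c2)cc1OC
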